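**Plan**
- The retrosynthesis cuts the prenyl olefin (cross-metathesis), the C6–allyl bond (Claisen shift from O5), O1–C2 of ring C (Mitsunobu), and finally the pair C8a–O1 / C4a–C4 (aryne insertion).
- Enabling feature: C8a–O1 and C4a–C4 sit on neighbouring carbons of ring A next to the C5 oxygen. This is an ortho-hydroxyaryl ketone, which a 3-alkoxyaryne forms from a carboxylic acid.
- Forward: the keto ester gives a silyl-protected β-hydroxy acid (ring B plus C2–C4), and 3,5-dimethoxyphenol gives the silyl triflate (ring A). The aryne step joins them, then ring C is closed.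
- End game: O5 is demethylated, an allyl group is moved from O5 to C6, and the allyl group is converted into prenyl.
- Stereochemistry: the only stereocentre is set as (R) by asymmetric hydrogenation of the β-keto ester and is inverted to (2S) in the Mitsunobu closure.

Key step: step 7

Assumption: flavanone numbering is used (ring A = benzo ring C4a–C8a, ring B = trimethoxyphenyl, ring C = pyranone). The (S)-bisphosphine is assigned from the usual facial preference of this catalyst family, under which β-aryl β-keto esters give the (R)-carbinol; if the sense proved opposite, the (R)-ligand would be used.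

**Route**

Step 1
Reactants: 1 ethyl 3-oxo-3-(3,4,5-trimethoxyphenyl)propanoate
Product: 2 ethyl (3R)-3-hydroxy-3-(3,4,5-trimethoxyphenyl)propanoate
Conditions: H2 (30 bar), [RuCl(p-cymene)((S)-SEGPHOS)]Cl (0.5 mol%), EtOH, 80 °C
Reagents that add atoms: none
Why: Noyori asymmetric hydrogenation of a β-keto ester, in which the substrate chelates ruthenium through both carbonyls and the (S)-bisphosphine should direct hydride to the ketone face that gives the (3R) carbinol, the only stereocentre of the route.

Step 2
Reactants: 2 ethyl (3R)-3-hydroxy-3-(3,4,5-trimethoxyphenyl)propanoate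
Product: 3 ethyl (3R)-3-[(triisopropylsilyl)oxy]-3-(3,4,5-trimethoxyphenyl)propanoate
Conditions: TIPSOTf, 2,6-lutidine, CH2Cl2, 0 °C to rt
Reagents that add atoms: triisopropylsilyl trifluoromethanesulfonate, CC(C)[Si](C(C)C)(C(C)C)OS(=O)(=O)C(F)(F)F
Why: Silylation of a secondary alcohol with a silyl triflate and a hindered pyridine base leaves the ester and aryl methyl ethers untouched, and the bulky silyl group is chosen to resist fluoride and β-elimination in step 7.

Step 3
Reactants: 3 ethyl (3R)-3-[(triisopropylsilyl)oxy]-3-(3,4,5-trimethoxyphenyl)propanoate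
Product: 4 (3R)-3-[(triisopropylsilyl)oxy]-3-(3,4,5-trimethoxyphenyl)propanoic acid
Conditions: LiOH·H2O, THF/H2O, 0 °C to rt; then 1 M HCl to pH 3 at 0 °C
Reagents that add atoms: lithium hydroxide, [Li+].[OH-]
Why: Ester saponification, in which the hindered silyl ether should survive hydroxide and a brief mildly acidic work-up and the low temperature should hold back E1cB loss of silanolate to the cinnamate.

Step 4
Reactants: 5 3,5-dimethoxyphenol
Product: 6 3,5-dimethoxyphenyl N-isopropylcarbamate
Conditions: i-PrNCO, Et3N (cat.), CH2Cl2, rt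
Reagents that add atoms: isopropyl isocyanate, CC(C)N=C=O
Why: Base-catalysed addition of a phenol to an isocyanate (carbamoylation) gives an N-monoalkyl carbamate that is a strong ortho-directing group and can later be removed under mild base.

Step 5
Reactants: 6 3,5-dimethoxyphenyl N-isopropylcarbamate
Product: 10 3,5-dimethoxy-2-(trimethylsilyl)phenyl N-isopropylcarbamate, via N-silyl carbamate 7 (not isolated), via aryllithium 8 (not isolated), via N-silyl C-silyl carbamate 9 (not isolated)
Conditions: TBSOTf, TMEDA, Et2O, 0 °C to rt; n-BuLi, TMEDA, −78 °C; TMSCl, −78 °C to rt; aq. NaHSO4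
Reagents that add atoms: tert-butyldimethylsilyl trifluoromethanesulfonate, CC(C)(C)[Si](C)(C)OS(=O)(=O)C(F)(F)F (silyl group of 7 to 9 only); n-butyllithium, [Li]CCCC (lithium of 8 only); chlorotrimethylsilane, C[Si](C)(C)Cl
Why: Directed ortho-metalation of an O-aryl carbamate, in which transient N-silylation masks the N–H, the carbamate and the neighbouring methoxy group together place lithium at C2 between them, chlorotrimethylsilane traps the aryllithium at −78 °C before an anionic Fries shift, and the N–Si bond is hydrolysed on acidic work-up.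

Step 6
Reactants: 10 3,5-dimethoxy-2-(trimethylsilyl)phenyl N-isopropylcarbamate
Product: 12 3,5-dimethoxy-2-(trimethylsilyl)phenyl trifluoromethanesulfonate, via 3,5-dimethoxy-2-(trimethylsilyl)phenol 11 (not isolated)
Conditions: DBU, Et2NH, MeCN, 40 °C; then PhNTf2, rt
Reagents that add atoms: N-phenylbis(trifluoromethanesulfonimide), O=S(=O)(N(c1ccccc1)S(=O)(=O)C(F)(F)F)C(F)(F)F
Why: E1cB cleavage of the N-monoalkyl carbamate by DBU (the released isocyanate is scavenged by diethylamine) gives the phenoxide, which the mild triflyl donor triflates in the same flask without protodesilylation.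

Step 7
Reactants: 4 (3R)-3-[(triisopropylsilyl)oxy]-3-(3,4,5-trimethoxyphenyl)propanoic acid; 12 3,5-dimethoxy-2-(trimethylsilyl)phenyl trifluoromethanesulfonate
Product: 14 (3R)-1-(2-hydroxy-4,6-dimethoxyphenyl)-3-[(triisopropylsilyl)oxy]-3-(3,4,5-trimethoxyphenyl)propan-1-one, via 3,5-dimethoxybenzyne 13 (not isolated)
Conditions: 4 (1 equiv), 12 (1.5 equiv), CsF (4 equiv), THF, 125 °C, sealed tube
Reagents that add atoms: none
Why: Fluoride attacks silicon of 12 and triflate leaves to give aryne 13; the caesium carboxylate of 4 then adds through oxygen to the aryne carbon remote from the flanking methoxy group (the future C8a), which places the aryl anion at the future C4a, where the adjacent C5–O dipole stabilises it. That anion attacks the carbonyl of the aryl ester just formed through a four-membered alkoxide, whose collapse cleaves the ester C–O bond and gives the ortho-acyl phenoxide, so that C8a–O1 and C4a–C4 are made in one operation. The closest known reaction type is the fluoride-induced insertion of arynes into the C–O bond of carboxylic acids to give ortho-hydroxyaryl ketones, which is reported to be regioselective for 3-alkoxyarynes. No ring is closed and no stereocentre is created; the carbinol centre lies β to the reacting carbonyl and should pass through unchanged. The selectivity needed is the regiochemistry of carboxylate addition, secured by the inductive effect of the methoxy group next to the aryne, and acyl transfer in preference to protonation of the aryl anion, favoured by the high temperature. The bulky triisopropylsilyl ether is chosen to withstand fluoride and to disfavour loss of silanolate from the product ketone.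

Step 8
Reactants: 14 (3R)-1-(2-hydroxy-4,6-dimethoxyphenyl)-3-[(triisopropylsilyl)oxy]-3-(3,4,5-trimethoxyphenyl)propan-1-one
Product: 15 (3R)-3-hydroxy-1-(2-hydroxy-4,6-dimethoxyphenyl)-3-(3,4,5-trimethoxyphenyl)propan-1-one
Conditions: HF·pyridine, pyridine, THF, 0 °C to rt
Reagents that add atoms: none
Why: Fluoride-mediated cleavage of a silyl ether under buffered, weakly acidic conditions, chosen over basic fluoride sources so that the β-hydroxy ketone neither undergoes retro-aldol cleavage nor dehydrates.

Step 9
Reactants: 15 (3R)-3-hydroxy-1-(2-hydroxy-4,6-dimethoxyphenyl)-3-(3,4,5-trimethoxyphenyl)propan-1-one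
Product: 16 (2S)-5,7-dimethoxy-2-(3,4,5-trimethoxyphenyl)chroman-4-one
Conditions: PPh3, DIAD, THF (dilute), 0 °C to rt
Reagents that add atoms: none
Why: Intramolecular Mitsunobu etherification, in which the benzylic alcohol is activated as its oxyphosphonium ion and displaced by the phenol oxygen in a 6-exo-tet SN2 closure, so ring C forms with inversion and C2 becomes (S).

Step 10
Reactants: 16 (2S)-5,7-dimethoxy-2-(3,4,5-trimethoxyphenyl)chroman-4-one
Product: 18 (2S)-5-hydroxy-7-methoxy-2-(3,4,5-trimethoxyphenyl)chroman-4-one, via dichloroboron chelate 17 (not isolated)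
Conditions: BCl3 (1.2 equiv), CH2Cl2, −78 to 0 °C; H2O work-up
Reagents that add atoms: boron trichloride, ClB(Cl)Cl (boron and chlorine stay only in chelate 17)
Why: Chelation-controlled Lewis acid demethylation, in which BCl3 bridges the C4 carbonyl and the peri C5 methoxy oxygen in a six-membered chelate so that chloride removes only that methyl group at low temperature, while the four methyl ethers that cannot chelate should remain.

Step 11
Reactants: 18 (2S)-5-hydroxy-7-methoxy-2-(3,4,5-trimethoxyphenyl)chroman-4-one; 19 allyl alcohol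
Product: 20 (2S)-5-(allyloxy)-7-methoxy-2-(3,4,5-trimethoxyphenyl)chroman-4-one
Conditions: PPh3, DIAD, THF, 0 °C to rt
Reagents that add atoms: none
Why: Mitsunobu O-alkylation of a phenol with a primary allylic alcohol runs under essentially neutral conditions and so avoids the base-induced opening of ring C to the chalcone that would racemise C2.

Step 12
Reactants: 20 (2S)-5-(allyloxy)-7-methoxy-2-(3,4,5-trimethoxyphenyl)chroman-4-one
Product: 21 (2S)-6-allyl-5-hydroxy-7-methoxy-2-(3,4,5-trimethoxyphenyl)chroman-4-one
Conditions: 1,2-dichlorobenzene, 180 °C, sealed tube, argon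
Reagents that add atoms: none
Why: Aromatic Claisen rearrangement, in which the [3,3] shift can deliver the allyl group only to C6 because the other ortho position (C4a) is substituted, and tautomerisation of the dienone restores the hydrogen-bonded C5 phenol.

Step 13
Reactants: 21 (2S)-6-allyl-5-hydroxy-7-methoxy-2-(3,4,5-trimethoxyphenyl)chroman-4-one; 22 2-methylbut-2-ene
Product: 23 artoflavanone, (2S)-5-hydroxy-7-methoxy-6-(3-methylbut-2-en-1-yl)-2-(3,4,5-trimethoxyphenyl)chroman-4-one
Conditions: 2-methylbut-2-ene (excess), second-generation Grubbs catalyst RuCl2(=CHPh)(H2IMes)(PCy3) (5 mol%), CH2Cl2, 40 °C, sealed tube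
Reagents that add atoms: none
Why: Olefin cross-metathesis of a terminal alkene with excess 2-methylbut-2-ene transfers an isopropylidene unit to give the trisubstituted prenyl olefin, which has no E/Z issue, and the chelated phenol and the ketone are tolerated by the ruthenium carbene.

**Compound list**

1 | ethyl 3-oxo-3-(3,4,5-trimethoxyphenyl)propanoate | CCOC(=O)CC(=O)c1cc(OC)c(OC)c(OC)c1 | starting material
2 | ethyl (3R)-3-hydroxy-3-(3,4,5-trimethoxyphenyl)propanoate | CCOC(=O)C[C@H](c1cc(OC)c(OC)c(OC)c1)O | intermediate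
3 | ethyl (3R)-3-[(triisopropylsilyl)oxy]-3-(3,4,5-trimethoxyphenyl)propanoate | CCOC(=O)C[C@H](c1cc(OC)c(OC)c(OC)c1)O[Si](C(C)C)(C(C)C)C(C)C | intermediate
4 | (3R)-3-[(triisopropylsilyl)oxy]-3-(3,4,5-trimethoxyphenyl)propanoic acid | OC(=O)C[C@H](c1cc(OC)c(OC)c(OC)c1)O[Si](C(C)C)(C(C)C)C(C)C | intermediate
5 | 3,5-dimethoxyphenol | COc1cc(O)cc(OC)c1 | starting material
6 | 3,5-dimethoxyphenyl N-isopropylcarbamate | COc1cc(OC)cc(OC(=O)NC(C)C)c1 | intermediate
7 | 3,5-dimethoxyphenyl N-(tert-butyldimethylsilyl)-N-isopropylcarbamate | COc1cc(OC)cc(OC(=O)N(C(C)C)[Si](C)(C)C(C)(C)C)c1 | intermediate (not isolated)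
8 | [2-{[N-(tert-butyldimethylsilyl)-N-isopropylcarbamoyl]oxy}-4,6-dimethoxyphenyl]lithium | COc1cc(OC)c([Li])c(OC(=O)N(C(C)C)[Si](C)(C)C(C)(C)C)c1 | intermediate (not isolated)
9 | 3,5-dimethoxy-2-(trimethylsilyl)phenyl N-(tert-butyldimethylsilyl)-N-isopropylcarbamate | COc1cc(OC)c([Si](C)(C)C)c(OC(=O)N(C(C)C)[Si](C)(C)C(C)(C)C)c1 | intermediate (not isolated)
10 | 3,5-dimethoxy-2-(trimethylsilyl)phenyl N-isopropylcarbamate | COc1cc(OC)c([Si](C)(C)C)c(OC(=O)NC(C)C)c1 | intermediate
11 | 3,5-dimethoxy-2-(trimethylsilyl)phenol (present as its DBU-H phenoxide) | COc1cc(O)c([Si](C)(C)C)c(OC)c1 | intermediate (not isolated)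
12 | 3,5-dimethoxy-2-(trimethylsilyl)phenyl trifluoromethanesulfonate | COc1cc(OC)c([Si](C)(C)C)c(OS(=O)(=O)C(F)(F)F)c1 | intermediate
13 | 3,5-dimethoxybenzyne (3,5-dimethoxy-1,2-didehydrobenzene) | COC1=CC(OC)=CC#C1 | intermediate (not isolated)
14 | (3R)-1-(2-hydroxy-4,6-dimethoxyphenyl)-3-[(triisopropylsilyl)oxy]-3-(3,4,5-trimethoxyphenyl)propan-1-one | COc1cc(O)c(C(=O)C[C@H](c2cc(OC)c(OC)c(OC)c2)O[Si](C(C)C)(C(C)C)C(C)C)c(OC)c1 | intermediate
15 | (3R)-3-hydroxy-1-(2-hydroxy-4,6-dimethoxyphenyl)-3-(3,4,5-trimethoxyphenyl)propan-1-one | COc1cc(O)c(C(=O)C[C@H](c2cc(OC)c(OC)c(OC)c2)O)c(OC)c1 | intermediate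
16 | (2S)-5,7-dimethoxy-2-(3,4,5-trimethoxyphenyl)chroman-4-one | COc1cc2c(c(OC)c1)C(=O)C[C@@H](c1cc(OC)c(OC)c(OC)c1)O2 | intermediate
17 | (2S)-5-[(dichloroboranyl)oxy]-7-methoxy-2-(3,4,5-trimethoxyphenyl)chroman-4-one (boron chelated to the C4 carbonyl) | COc1cc2c(c(OB(Cl)Cl)c1)C(=O)C[C@@H](c1cc(OC)c(OC)c(OC)c1)O2 | intermediate (not isolated)
18 | (2S)-5-hydroxy-7-methoxy-2-(3,4,5-trimethoxyphenyl)chroman-4-one | COc1cc2c(c(O)c1)C(=O)C[C@@H](c1cc(OC)c(OC)c(OC)c1)O2 | intermediate
19 | allyl alcohol (prop-2-en-1-ol) | C=CCO | starting material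
20 | (2S)-5-(allyloxy)-7-methoxy-2-(3,4,5-trimethoxyphenyl)chroman-4-one | COc1cc2c(c(OCC=C)c1)C(=O)C[C@@H](c1cc(OC)c(OC)c(OC)c1)O2 | intermediate
21 | (2S)-6-allyl-5-hydroxy-7-methoxy-2-(3,4,5-trimethoxyphenyl)chroman-4-one | COc1cc2c(c(O)c1CC=C)C(=O)C[C@@H](c1cc(OC)c(OC)c(OC)c1)O2 | intermediate
22 | 2-methylbut-2-ene | CC=C(C)C | starting material
23 | artoflavanone, (2S)-5-hydroxy-7-methoxy-6-(3-methylbut-2-en-1-yl)-2-(3,4,5-trimethoxyphenyl)chroman-4-one | COc1cc2c(c(O)c1CC=C(C)C)C(=O)C[C@@H](c1cc(OC)c(OC)c(OC)c1)O2 | target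

**Step count**

Total: 13 steps. Longest linear sequence: 10 steps (steps 1–3 then 7–13, or equally steps 4–6 then 7–13).

**Steps most likely to fail**

1. Step 7 (aryne insertion). Three processes could compete with the intended one. The aryl anion may be protonated before acyl transfer, which stops at O-arylation. Hot fluoride may cleave the silyl ether, or silanolate may be lost from the product ketone by E1cB, and re-closure of the resulting enone would erase the stereocentre. The product phenoxide may also be arylated by a second aryne.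
Fallback: the two fragments are joined with reversed polarity, setting out from acid 4 and phenol 5 and returning at 14. Phenol 5 is protected (MOMCl, i-Pr2NEt, CH2Cl2) as 1,3-dimethoxy-5-(methoxymethoxy)benzene F1. Acid 4 is converted (MeNHOMe·HCl, EDC·HCl, i-Pr2NEt, CH2Cl2) into the Weinreb amide (3R)-N-methoxy-N-methyl-3-[(triisopropylsilyl)oxy]-3-(3,4,5-trimethoxyphenyl)propanamide F2. Ortho-lithiation of F1 between the acetal oxygen and the neighbouring methoxy group (n-BuLi, TMEDA, THF, 0 °C) gives [2,4-dimethoxy-6-(methoxymethoxy)phenyl]lithium F3. Addition of F3 to F2 at −78 °C should give (3R)-1-[2,4-dimethoxy-6-(methoxymethoxy)phenyl]-3-[(triisopropylsilyl)oxy]-3-(3,4,5-trimethoxyphenyl)propan-1-one F4. Selective cleavage of the phenolic acetal (NaHSO4 on silica, CH2Cl2, rt) then gives 14.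

2. Step 9 (Mitsunobu closure). The activated benzylic oxyphosphonium ion may undergo E1cB elimination towards the enone instead of displacement. It may also ionise at the electron-rich benzylic position, which would erode enantiopurity.
Fallback: stereospecific substitution is replaced by thermodynamic closure and resolution, setting out from 15 and returning at 16. Diol 15 is dehydrated (p-TsOH cat., toluene, 80 °C) to the chalcone (E)-1-(2-hydroxy-4,6-dimethoxyphenyl)-3-(3,4,5-trimethoxyphenyl)prop-2-en-1-one F5. F5 is cyclised by oxa-Michael addition (NaOAc, EtOH, reflux) to racemic (2RS)-5,7-dimethoxy-2-(3,4,5-trimethoxyphenyl)chroman-4-one F6. Preparative chromatography on a cellulose-based chiral stationary phase then separates 16 from (2R)-5,7-dimethoxy-2-(3,4,5-trimethoxyphenyl)chroman-4-one F7. F7 can be re-equilibrated to F6 under the NaOAc conditions and recycled.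

3. Step 12 (Claisen rearrangement). At 180 °C ring C may open reversibly by retro-oxa-Michael reaction, with loss of configuration at C2. A following Cope shift may carry the allyl group on to C8, or conversion may stay incomplete.
Fallback: the carbon substituent is introduced by halogenation and cross-coupling, setting out from 18 and returning directly at 23, so that steps 11 to 13 are bypassed. Iodination ortho to the free C5 hydroxyl (NIS, DMF, rt) should give (2S)-5-hydroxy-6-iodo-7-methoxy-2-(3,4,5-trimethoxyphenyl)chroman-4-one F8. Stille coupling of F8 with tributyl(3-methylbut-2-en-1-yl)stannane (Pd(PPh3)4, DMF, 90 °C) then gives 23.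

**Further compounds**

F1 | step 7 | 1,3-dimethoxy-5-(methoxymethoxy)benzene | COCOc1cc(OC)cc(OC)c1
F2 | step 7 | (3R)-N-methoxy-N-methyl-3-[(triisopropylsilyl)oxy]-3-(3,4,5-trimethoxyphenyl)propanamide | CON(C)C(=O)C[C@H](c1cc(OC)c(OC)c(OC)c1)O[Si](C(C)C)(C(C)C)C(C)C
F3 | step 7 | [2,4-dimethoxy-6-(methoxymethoxy)phenyl]lithium | [Li]c1c(OC)cc(OC)cc1OCOC
F4 | step 7 | (3R)-1-[2,4-dimethoxy-6-(methoxymethoxy)phenyl]-3-[(triisopropylsilyl)oxy]-3-(3,4,5-trimethoxyphenyl)propan-1-one | COCOc1cc(OC)cc(OC)c1C(=O)C[C@H](c1cc(OC)c(OC)c(OC)c1)O[Si](C(C)C)(C(C)C)C(C)C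
F5 | step 9 | (E)-1-(2-hydroxy-4,6-dimethoxyphenyl)-3-(3,4,5-trimethoxyphenyl)prop-2-en-1-one | COc1cc(O)c(C(=O)/C=C/c2cc(OC)c(OC)c(OC)c2)c(OC)c1
F6 | step 9 | (2RS)-5,7-dimethoxy-2-(3,4,5-trimethoxyphenyl)chroman-4-one (racemate) | COc1cc2c(c(OC)c1)C(=O)CC(c1cc(OC)c(OC)c(OC)c1)O2
F7 | step 9 | (2R)-5,7-dimethoxy-2-(3,4,5-trimethoxyphenyl)chroman-4-one | COc1cc2c(c(OC)c1)C(=O)C[C@H](c1cc(OC)c(OC)c(OC)c1)O2
F8 | step 12 | (2S)-5-hydroxy-6-iodo-7-methoxy-2-(3,4,5-trimethoxyphenyl)chroman-4-one | COc1cc2c(c(O)c1I)C(=O)C[C@@H](c1cc(OC)c(OC)c(OC)c1)O2
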